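**Retrosynthetic overview**
- The C15 acid comes from a Horner–Wadsworth–Emmons reaction on the C13 methyl ketone at the end; the 6-acetate comes from acylation of the secondary alcohol.
- The C8 carbinol comes from methyl addition to a beta-hydroxy ketone. The C6–O bond, which carries the acetate, is the key bond: it is made by conjugate oxygenation of a cis-fused enone on its convex face.
- The C9 side chain comes from alpha-prime alkylation of the same enone with a ketal bromide.
- The enone comes from a cis-decalone by 1,3-carbonyl transposition, opened by a new palladium-catalysed dehydrogenative beta-methoxylation (a second C–O bond formation).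
- Ring order: ring B is bought as 3-methylcyclohex-2-enone, with C10 set by copper-catalysed asymmetric conjugate addition; ring A is closed second by cation/enol acetate cyclisation, which sets the cis C5.

Assumption: the SMILES is read literally with labdane numbering: a cis-fused decalin with H5, the C10 methyl, the C9 side chain, the C8 methyl and the 6-acetoxy group on one face and the 8-hydroxyl on the other (5S,6S,8S,9S,10R).

**Step 1**
Reactants: 1 3-methylcyclohex-2-en-1-one; 2 5-bromo-2-methylpent-2-ene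
Product: 5 (R)-3-methyl-3-(4-methylpent-3-en-1-yl)cyclohex-1-en-1-yl acetate, via Grignard reagent 3 (not isolated), via magnesium enolate 4 (not isolated)
Conditions: Mg, Et2O (from 2); Cu(OSO2CF3)2 (3 mol %), chiral C2-symmetric imidazolinium NHC precursor (4 mol %), Et2O, −30 °C; then Ac2O, −30 °C to rt
Reagents that add atoms: acetic anhydride, CC(=O)OC(C)=O
Why: Alexakis-type copper–NHC-catalysed asymmetric conjugate addition of the Grignard reagent to the beta-methyl enone builds the C10 quaternary stereocentre under catalyst control (ligand enantiomer chosen for the R centre), and House-type O-acetylation of the regiodefined magnesium enolate fixes the enol double bond toward C5.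

**Step 2**
Reactants: 5 (R)-3-methyl-3-(4-methylpent-3-en-1-yl)cyclohex-1-en-1-yl acetate
Product: 6 (4aS,8aS)-4a,8,8-trimethyloctahydronaphthalen-1(2H)-one (cis-fused)
Conditions: CF3SO3H (1.1 equiv), CH2Cl2, −78 to −20 °C; aq. NaHCO3
Reagents that add atoms: none
Why: Proton-initiated cation–olefin cyclisation terminated by an enol ester: the tertiary cation from the trisubstituted alkene is captured by the enol acetate carbon in a six-ring closure anti to the pseudo-axial C10 methyl, which sets H5 cis to that methyl, and the acid is expected to equilibrate C5 toward this same cis ketone, which avoids the double clash between the gem-dimethyl group and the carbonyl oxygen.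

**Step 3**
Reactants: 6 (4aS,8aS)-4a,8,8-trimethyloctahydronaphthalen-1(2H)-one
Product: 7 (4aS,8aS)-3-methoxy-4a,8,8-trimethyl-4a,5,6,7,8,8a-hexahydronaphthalen-1(4H)-one
Conditions: Pd(O2CCF3)2 (10 mol %), DMSO (20 mol %), CF3CO2H (20 mol %), O2 (1 atm), MeOH/chlorobenzene 1:1, 60 °C
Reagents that add atoms: methanol, CO
Why: Proposed new method: a divalent palladium enolate of 6 can undergo beta-hydride elimination only toward C7/C8 (C5 has no beta-hydrogen because C4 and C10 are quaternary), methanol then adds Wacker-fashion to the beta-carbon of the palladium-bound enone and a second beta-hydride elimination gives the vinylogous ester while O2 returns zerovalent palladium to the divalent state, aromatisation being impossible because of the quaternary C10, so the step forms the C8–O bond that fixes the oxygen pattern of ring B; the closest known reactions are Stahl-type aerobic dehydrogenation of cyclohexanones and Wacker-type oxidation of enones to beta-dicarbonyl compounds.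

**Step 4**
Reactants: 7 (4aS,8aS)-3-methoxy-4a,8,8-trimethyl-4a,5,6,7,8,8a-hexahydronaphthalen-1(4H)-one
Product: 9 (4aS,8aS)-5,5,8a-trimethyl-4a,5,6,7,8,8a-hexahydronaphthalen-2(1H)-one, via allylic alcohol 8 (not isolated)
Conditions: LiAlH4, Et2O, 0 °C; then 2 M HCl, THF, rt
Reagents that add atoms: water, O
Why: Stork–Danheiser reductive carbonyl transposition: hydride adds 1,2 to the vinylogous ester and aqueous acid ionises the allylic alcohol through the methoxy-stabilised cation, whose hydrolysis gives the transposed enone with C5 and C10 untouched.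

**Step 5**
Reactants: 9 (4aS,8aS)-5,5,8a-trimethyl-4a,5,6,7,8,8a-hexahydronaphthalen-2(1H)-one; 10 2-(2-bromoethyl)-2-methyl-1,3-dioxolane
Product: 11 (1S,4aS,8aR)-5,5,8a-trimethyl-1-[2-(2-methyl-1,3-dioxolan-2-yl)ethyl]-4a,5,6,7,8,8a-hexahydronaphthalen-2(1H)-one
Conditions: LiN(iPr)2, THF, −78 °C; then 10, DMPU, −78 to −10 °C
Reagents that add atoms: none
Why: Kinetic alpha-prime enolate alkylation: LiN(iPr)2 removes a proton from the only CH2 next to the carbonyl, and the primary bromide is attacked on the convex face of the cis-fused enolate, anti to the pseudo-axial C10–C1 bond of ring A, so the side chain ends up cis to the C10 methyl (C9 set).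

**Step 6**
Reactants: 11 (1S,4aS,8aR)-5,5,8a-trimethyl-1-[2-(2-methyl-1,3-dioxolan-2-yl)ethyl]-4a,5,6,7,8,8a-hexahydronaphthalen-2(1H)-one
Product: 13 (1S,4S,4aS,8aR)-4-hydroxy-5,5,8a-trimethyl-1-[2-(2-methyl-1,3-dioxolan-2-yl)ethyl]octahydronaphthalen-2(1H)-one, via C6 boronate 12 (not isolated)
Conditions: CuCl (5 mol %), NaOtBu (10 mol %), Xantphos (5 mol %), B2pin2, MeOH, THF, rt; then 30% H2O2, pH 7 phosphate buffer, 0 °C
Reagents that add atoms: bis(pinacolato)diboron (boryl group of 12 only), CC1(C)OB(OC1(C)C)B2OC(C)(C)C(C)(C)O2; hydrogen peroxide (oxygen of 13), OO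
Why: Yun-type beta-boration by a monovalent copper boryl complex adds boron to C6 on the convex face, anti to the neighbouring quaternary C4 and syn to H5, and the C–B bond is oxidised with retention, so the new C6–O bond is cis to H5 and to the C10 methyl.

**Step 7**
Reactants: 13 (1S,4S,4aS,8aR)-4-hydroxy-5,5,8a-trimethyl-1-[2-(2-methyl-1,3-dioxolan-2-yl)ethyl]octahydronaphthalen-2(1H)-one
Product: 15 4-[(1S,2S,4S,4aS,8aR)-2,4-dihydroxy-2,5,5,8a-tetramethyldecahydronaphthalen-1-yl]butan-2-one, via diol ketal 14 (not isolated)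
Conditions: CeCl3 (3 equiv), MeMgBr (3 equiv), THF, −78 to 0 °C; then 1 M HCl, THF, rt
Reagents that add atoms: methylmagnesium bromide, C[Mg]Br; water (oxygen of the released ketone), O
Why: Imamoto organocerium addition (low basicity, so no retro-aldol or beta-elimination) attacks the C8 ketone from the convex face because the axial trajectory on the other face is blocked by the syn-axial C1 methylene of ring A, giving the C8 methyl cis and the hydroxyl trans to the C10 methyl, and the acidic work-up hydrolyses the dioxolane.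

**Step 8**
Reactants: 15 4-[(1S,2S,4S,4aS,8aR)-2,4-dihydroxy-2,5,5,8a-tetramethyldecahydronaphthalen-1-yl]butan-2-one
Product: 16 4-[(1S,2S,4S,4aS,8aR)-4-acetoxy-2-hydroxy-2,5,5,8a-tetramethyldecahydronaphthalen-1-yl]butan-2-one
Conditions: Ac2O (1.5 equiv), pyridine, DMAP (5 mol %), CH2Cl2, 0 °C to rt
Reagents that add atoms: acetic anhydride, CC(=O)OC(C)=O
Why: DMAP-catalysed acylation discriminates the secondary equatorial C6 hydroxyl from the hindered tertiary C8 hydroxyl, and no stereocentre changes.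

**Step 9**
Reactants: 16 4-[(1S,2S,4S,4aS,8aR)-4-acetoxy-2-hydroxy-2,5,5,8a-tetramethyldecahydronaphthalen-1-yl]butan-2-one; 17 prop-2-en-1-yl 2-(diethoxyphosphoryl)acetate
Product: 18 prop-2-en-1-yl (2E)-5-[(1S,2S,4S,4aS,8aR)-4-acetoxy-2-hydroxy-2,5,5,8a-tetramethyldecahydronaphthalen-1-yl]-3-methylpent-2-enoate
Conditions: NaH (2.2 equiv), 17 (1.5 equiv), THF, 0 to 50 °C; chromatography
Reagents that add atoms: none
Why: Horner–Wadsworth–Emmons olefination of the methyl ketone gives the trisubstituted enoate mainly as the E isomer (reversible addition, thermodynamic control), the minor Z isomer being removed by chromatography.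

**Step 10**
Reactants: 18 prop-2-en-1-yl (2E)-5-[(1S,2S,4S,4aS,8aR)-4-acetoxy-2-hydroxy-2,5,5,8a-tetramethyldecahydronaphthalen-1-yl]-3-methylpent-2-enoate
Product: 19 (2E)-5-[(1S,2S,4S,4aS,8aR)-4-acetoxy-2-hydroxy-2,5,5,8a-tetramethyldecahydronaphthalen-1-yl]-3-methylpent-2-enoic acid (CNP0221670.1)
Conditions: Pd(PPh3)4 (5 mol %), morpholine, THF, rt
Reagents that add atoms: none
Why: Tsuji–Trost deallylation: zerovalent palladium ionises the allyl ester and morpholine traps the allyl fragment, releasing the acid under neutral conditions that spare the acetate and the tertiary alcohol.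

**Compound list**
1 | 3-methylcyclohex-2-en-1-one | CC1=CC(=O)CCC1 | starting material
2 | 5-bromo-2-methylpent-2-ene | CC(C)=CCCBr | starting material
3 | (4-methylpent-3-en-1-yl)magnesium bromide | CC(C)=CCC[Mg]Br | intermediate
4 | bromomagnesium (R)-3-methyl-3-(4-methylpent-3-en-1-yl)cyclohex-1-en-1-olate | Br[Mg]OC1=C[C@@](C)(CCC=C(C)C)CCC1 | intermediate
5 | (R)-3-methyl-3-(4-methylpent-3-en-1-yl)cyclohex-1-en-1-yl acetate | CC(=O)OC1=C[C@@](C)(CCC=C(C)C)CCC1 | intermediate
6 | (4aS,8aS)-4a,8,8-trimethyloctahydronaphthalen-1(2H)-one, cis-fused | O=C1CCC[C@]2(C)CCCC(C)(C)[C@H]12 | intermediate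
7 | (4aS,8aS)-3-methoxy-4a,8,8-trimethyl-4a,5,6,7,8,8a-hexahydronaphthalen-1(4H)-one | O=C1C=C(OC)C[C@]2(C)CCCC(C)(C)[C@H]12 | intermediate
8 | (4aS,8aS)-3-methoxy-4a,8,8-trimethyl-1,4,4a,5,6,7,8,8a-octahydronaphthalen-1-ol, C1 epimers, centre removed in the same step | OC1C=C(OC)C[C@]2(C)CCCC(C)(C)[C@H]12 | intermediate
9 | (4aS,8aS)-5,5,8a-trimethyl-4a,5,6,7,8,8a-hexahydronaphthalen-2(1H)-one | C1=CC(=O)C[C@]2(C)CCCC(C)(C)[C@H]12 | intermediate
10 | 2-(2-bromoethyl)-2-methyl-1,3-dioxolane | CC1(CCBr)OCCO1 | starting material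
11 | (1S,4aS,8aR)-5,5,8a-trimethyl-1-[2-(2-methyl-1,3-dioxolan-2-yl)ethyl]-4a,5,6,7,8,8a-hexahydronaphthalen-2(1H)-one | C1=CC(=O)[C@@H](CCC3(C)OCCO3)[C@]2(C)CCCC(C)(C)[C@H]12 | intermediate
12 | (1S,4S,4aS,8aR)-5,5,8a-trimethyl-1-[2-(2-methyl-1,3-dioxolan-2-yl)ethyl]-4-(4,4,5,5-tetramethyl-1,3,2-dioxaborolan-2-yl)octahydronaphthalen-2(1H)-one | CC1(C)OB(OC1(C)C)[C@H]4CC(=O)[C@@H](CCC3(C)OCCO3)[C@]5(C)CCCC(C)(C)[C@H]45 | intermediate
13 | (1S,4S,4aS,8aR)-4-hydroxy-5,5,8a-trimethyl-1-[2-(2-methyl-1,3-dioxolan-2-yl)ethyl]octahydronaphthalen-2(1H)-one | O[C@H]1CC(=O)[C@@H](CCC3(C)OCCO3)[C@]2(C)CCCC(C)(C)[C@H]12 | intermediate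
14 | (1S,2S,4S,4aS,8aR)-2,5,5,8a-tetramethyl-1-[2-(2-methyl-1,3-dioxolan-2-yl)ethyl]decahydronaphthalene-2,4-diol | O[C@H]1C[C@](C)(O)[C@@H](CCC3(C)OCCO3)[C@]2(C)CCCC(C)(C)[C@H]12 | intermediate
15 | 4-[(1S,2S,4S,4aS,8aR)-2,4-dihydroxy-2,5,5,8a-tetramethyldecahydronaphthalen-1-yl]butan-2-one | O[C@H]1C[C@](C)(O)[C@@H](CCC(C)=O)[C@]2(C)CCCC(C)(C)[C@H]12 | intermediate
16 | 4-[(1S,2S,4S,4aS,8aR)-4-acetoxy-2-hydroxy-2,5,5,8a-tetramethyldecahydronaphthalen-1-yl]butan-2-one | CC(=O)O[C@H]1C[C@](C)(O)[C@@H](CCC(C)=O)[C@]2(C)CCCC(C)(C)[C@H]12 | intermediate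
17 | prop-2-en-1-yl 2-(diethoxyphosphoryl)acetate | CCOP(=O)(CC(=O)OCC=C)OCC | starting material
18 | prop-2-en-1-yl (2E)-5-[(1S,2S,4S,4aS,8aR)-4-acetoxy-2-hydroxy-2,5,5,8a-tetramethyldecahydronaphthalen-1-yl]-3-methylpent-2-enoate | CC(=O)O[C@H]1C[C@](C)(O)[C@@H](CC/C(C)=C/C(=O)OCC=C)[C@]2(C)CCCC(C)(C)[C@H]12 | intermediate
19 | (2E)-5-[(1S,2S,4S,4aS,8aR)-4-acetoxy-2-hydroxy-2,5,5,8a-tetramethyldecahydronaphthalen-1-yl]-3-methylpent-2-enoic acid | CC(=O)O[C@H]1C[C@](C)(O)[C@@H](CC/C(C)=C/C(=O)O)[C@]2(C)CCCC(C)(C)[C@H]12 | target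

**Step count and risks**
Total step count: 10. Longest linear sequence: 10 steps (1 to 19).

The three steps most likely to fail:

Step 2 (ring A closure). The enol acetate may be protonated before the alkene, a carbonyl-ene side reaction may compete, or the trans-fused ketone may form. The fallback sets out from 2 (with 1) and comes back at 6. Acid-catalysed Markovnikov addition of methanol to 2 (MeOH, H2SO4 cat.) gives 1-bromo-4-methoxy-4-methylpentane F1. Its Grignard reagent is added to 1 with the step 1 catalyst and the enolate is trapped with Me3SiCl to give (S)-{[3-(4-methoxy-4-methylpentyl)-3-methylcyclohex-1-en-1-yl]oxy}trimethylsilane F2, which has the same spatial arrangement as 5. TiCl4 in CH2Cl2 at −78 °C then ionises the tertiary methyl ether and the silyl enol ether captures the cation (Reetz/Mukaiyama-type tertiary alkylation, kinetic, no free acid), giving 6.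

Step 3 (the proposed dehydrogenative beta-methoxylation). The catalyst may stop at the enone or not turn over. The fallback uses known chemistry, sets out from 6 and comes back at 9, leaving out 7 and 8. IBX dehydrogenation of 6 (or Saegusa–Ito oxidation with Pd(OAc)2 of its kinetic silyl enol ether) gives (4aS,8aS)-4a,8,8-trimethyl-4a,5,6,7,8,8a-hexahydronaphthalen-1(4H)-one F3. Weitz–Scheffer epoxidation (H2O2, NaOH, MeOH) on the convex face gives the 2,3-epoxy ketone F4. Wharton transposition (N2H4·H2O, AcOH cat.) gives (4aS,8aS)-5,5,8a-trimethyl-1,2,4a,5,6,7,8,8a-octahydronaphthalen-2-ol F5, and MnO2 oxidation gives 9.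

Step 7 (facial selectivity of methyl addition at C8). If the organocerium reagent attacks from the other face, the wrong C8 epimer results. The fallback sets out from 13 and comes back at 16; it builds C8 with carbon first and oxygen second, so the same facial preference now gives the required epimer. Acetylation of 13 (Ac2O, pyridine, DMAP) gives the 4-acetoxy ketone F6. Non-basic Takai–Lombardo methylenation (Zn, CH2Br2, TiCl4) gives the 2-methylidene compound F7. Mukaiyama hydration (Mn(dpm)3 cat., PhSiH3, O2, iPrOH) gives the tertiary alcohol F8, and 1 M HCl in THF removes the dioxolane to give 16.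

**Further compounds**
F1 | step 2 | 1-bromo-4-methoxy-4-methylpentane | COC(C)(C)CCCBr
F2 | step 2 | (S)-{[3-(4-methoxy-4-methylpentyl)-3-methylcyclohex-1-en-1-yl]oxy}trimethylsilane | C[Si](C)(C)OC1=C[C@@](C)(CCCC(C)(C)OC)CCC1
F3 | step 3 | (4aS,8aS)-4a,8,8-trimethyl-4a,5,6,7,8,8a-hexahydronaphthalen-1(4H)-one | O=C1C=CC[C@]2(C)CCCC(C)(C)[C@H]12
F4 | step 3 | (4aS,8aS)-2,3-epoxy-4a,8,8-trimethyloctahydronaphthalen-1(2H)-one, epoxide cis to the angular methyl | O=C1[C@H]3O[C@H]3C[C@]2(C)CCCC(C)(C)[C@H]12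
F5 | step 3 | (4aS,8aS)-5,5,8a-trimethyl-1,2,4a,5,6,7,8,8a-octahydronaphthalen-2-ol, hydroxyl cis to the angular methyl | C1=C[C@@H](O)C[C@]2(C)CCCC(C)(C)[C@H]12
F6 | step 7 | (1S,4S,4aS,8aR)-4-acetoxy-5,5,8a-trimethyl-1-[2-(2-methyl-1,3-dioxolan-2-yl)ethyl]octahydronaphthalen-2(1H)-one | CC(=O)O[C@H]1CC(=O)[C@@H](CCC3(C)OCCO3)[C@]2(C)CCCC(C)(C)[C@H]12
F7 | step 7 | 2-methylidene analogue of F6 (4-acetoxy-5,5,8a-trimethyl-2-methylidene-1-[2-(2-methyl-1,3-dioxolan-2-yl)ethyl]decahydronaphthalene, configuration as in F6) | CC(=O)O[C@H]1CC(=C)[C@@H](CCC3(C)OCCO3)[C@]2(C)CCCC(C)(C)[C@H]12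
F8 | step 7 | (1S,2S,4S,4aS,8aR)-4-acetoxy-2,5,5,8a-tetramethyl-1-[2-(2-methyl-1,3-dioxolan-2-yl)ethyl]decahydronaphthalen-2-ol | CC(=O)O[C@H]1C[C@](C)(O)[C@@H](CCC3(C)OCCO3)[C@]2(C)CCCC(C)(C)[C@H]12
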